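## The problem

Bleochrin B (20) is an achiral pentaphenol: two benzene rings joined by a CH2CH2 bridge and carrying four 4-hydroxybenzyl groups. It has no stereocentre, so the difficulty is purely one of regiochemistry on a crowded ring. Ring A is hexasubstituted: OMe at C1, 4-hydroxybenzyl at C2, C4 and C6, a free OH at C3 and the ethylene bridge at C5. No position is free for a directing or blocking group. Apart from the O-methyl group, ring A is symmetrical about the C2–C5 axis, so the real decision is which of its two oxygens is methylated while five other phenols end up free. Ring B is simple: the bridge at B1, a 4-hydroxybenzyl group at B2 and a hydroxyl at B5, para to that benzyl group. The electron-rich phenols and the 4-hydroxybenzyl units (which ionise to quinone methides under strong acid and oxidise under aerobic base) must stay masked until the end and be released under neutral conditions that spare the methyl ether. The feature that opens the molecule is that C2–C3–C4–C5 of ring A (benzyl, oxygen, benzyl, alkyl) is the C3–C6 diene of a triketide-type 4-oxygenated 3,5-dibenzyl-2-pyrone, while C1–C6 (methoxy, benzyl) is an alkynyl methyl ether, so the two ring A oxygens can arrive from different partners.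

## Retrosynthesis

**Unmasking (20 from 19 from 18).** The five O–CH2Ph bonds are cut last and the C3 O–S bond just before. Benzyl ethers are preferred to methyl ethers (their cleavage would not spare the C1 methoxy group) and to silyl ethers (too labile for the enolate chemistry). The C3 oxygen carries a tosylate rather than a sixth benzyl group because the sulfonate is needed in the ring-forming step. The forward steps ask for hydroxide attack at a flanked aryl sulfonate, done while all other phenols are still benzylated, and then a neutral hydrogenolysis.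

**Ring A (18 from 13 and 16).** The C1–C2 and C5–C6 bonds are cut, with one carbon lost as CO2 on the way forward, through the bridged lactone 17. The neighbouring options are the C2–C3/C6–C1 cut (a cyclobutenone benzannulation) and stepwise benzylation of a resorcinol. Stepwise benzylation cannot tell ring A from four other electron-rich rings. The chosen cut places four contiguous substituted carbons in the 2-pyrone 13, whose substitution is fixed by connectivity, and two carbons in the alkyne 16, which brings the methoxy group. The forward reaction must be an inverse-demand Diels–Alder reaction of a tetrasubstituted diene with one orientation, followed by cycloreversion.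

**Alkyne (16 from 14 and 4, via 15).** The C(sp)–CH2 bond is cut to lithium methoxyacetylide 15, made from chloroacetaldehyde dimethyl acetal 14, and 4-benzyloxybenzyl chloride 4. The methyl ynol ether is chosen over higher alkyl ethers because it has no β-hydrogen and cannot fragment to a ketene on heating. The forward step is an SN2 alkylation that must not isomerise the propargylic, benzylic CH2.

**Pyrone (13 from 12 from 11).** The S–O bond and then the lactone O–C(=O) bond are cut, leading to the open 3,5-dioxo ester 11. The 4-hydroxy-2-pyrone is a vinylogous acid, so sulfonylation at O4 and enol-lactonisation of 11 are both standard.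

**Triketide chain (11 from 10 and 7).** The C4–C5 bond of the heptanoate is cut, giving the γ-carbanion of the β-keto ester 10 and the ring B acyl donor 7. A Weinreb amide is chosen as the acyl donor because its tetrahedral adduct survives until work-up, so the acidic tricarbonyl product cannot quench the dianion. The two stereocentres of 11 are irrelevant; both become sp2 in the pyrone.

**β-Keto ester (10 from 9 from 8).** The C2–C3 bond is cut by a Claisen disconnection into two molecules of methyl 3-(4-benzyloxyphenyl)propanoate 9, the O-benzyl ether of the commercial phenol ester 8. One ester therefore supplies both the C3 and the C5 benzyl groups of the pyrone.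

**Ring B acyl donor (7 from 6, from 3 and 4 via 5, from 2, from 1).** The amide C–N bond, the aryl–CH2 bond, the C–Br bond and the O–benzyl bond are cut in turn. The aryl–CH2 bond is made by Negishi coupling of the benzylzinc reagent 5 (from 4) with aryl bromide 3. The bromine is placed para to the benzyloxy group of 2, exactly where ring B needs its benzyl group. The propanoate chain is present from the start in the commercial ester 1, so no alkene has to be reduced beside benzyl ethers.

## Roads not taken

**Alternative 1:** The four 4-hydroxyphenyl rings are cut away. Each would be grown from a 3-oxopropyl arm of the tetra-aldehyde A1 and but-3-en-2-one A2 under secondary-amine catalysis, giving the tetrakis-cyclohexenone A3 as a mixture of diastereomers. A fourfold dehydrogenation to phenols would follow.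
- Merits: eight C–C bonds and four rings in one operation, a reaction of known type, and phenols that appear unprotected, so fewer protecting groups are needed than in the chosen plan.
- Weak points: the rings it builds are the ones available for nothing in 4-benzyloxybenzyl chloride 4. A1 still contains the hexasubstituted ring A with its O-methyl/O-H distinction, so the real problem is untouched. Any inefficiency of the annulation is raised to the fourth power, and a fourfold oxidation must then spare five benzylic CH2 groups.
- Comparison: the chosen plan gives up the protecting-group economy but spends its key step on ring A, the only ring that cannot be bought.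

**Alternative 2:** Ring B is cut at B1–B2 and B5–B6. The alkynone A4 would react with 1-methoxy-3-trimethylsilyloxybuta-1,3-diene A5, and loss of methanol and the silyl group would give the ring B phenol A6.
- Merits: this cycloaddition is a safer reaction than the pyrone cycloaddition of the chosen plan. Its orientation is fixed by the ynone, and the ring B hydroxyl emerges free.
- Weak points: A4 already contains the complete hexasubstituted ring A, so the hard part is moved into the starting material. The diaryl ketone of A6 must later be reduced to CH2. Ring B costs only three steps from the commercial ester 1 in the chosen route.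
- Comparison: the chosen plan sets against the safer cycloaddition a key step that is riskier but solves the actual problem.

**Alternative 3:** Ring A is cut at C2–C3 and C6–C1. The cyclobutenone A7 would be heated with the same alkyne 16 in a Danheiser benzannulation, giving A8, which is identical with 19.
- Merits: this road is better than the chosen one in two respects. The C3 hydroxyl appears free, saving the sulfonate steps. The benzannulation of cyclobutenones with alkoxyalkynes is an established route to resorcinol monoethers, whereas the pyrone reaction at this substitution level is not.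
- Weak points: A7 is a 2,3,4-trisubstituted cyclobutenone with three different carbon substituents. Its usual synthesis, a ketene–alkyne [2+2] cycloaddition with an unsymmetrical dialkylalkyne, has no bias between the C2 and C3 substituents, and the wrong regioisomer would move the bridge from C5 to C6. Its C4–H is also enolisable, and a fully substituted vinylketene is at the edge of the method.
- Comparison: the chosen plan sets against the better-precedented ring closure a precursor, pyrone 13, assembled from three ester-level pieces with every substituent fixed by connectivity.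

Key step: step 11

Assumption: the hydroxyphenylpropanoates 1 and 8 are bought as their methyl esters; each would otherwise be one Fischer esterification from the corresponding commercial acid.

## Route

Step 1
Reactants: 1 methyl 3-(3-hydroxyphenyl)propanoate
Product: 2 methyl 3-(3-benzyloxyphenyl)propanoate
Conditions: BnBr, K2CO3, acetone, reflux
Reagents that add atoms: benzyl bromide, BrCc1ccccc1
Why: Williamson ether synthesis; the phenoxide is the only nucleophile present and the methyl ester is inert to carbonate in acetone.

Step 2
Reactants: 2 methyl 3-(3-benzyloxyphenyl)propanoate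
Product: 3 methyl 3-(5-benzyloxy-2-bromophenyl)propanoate
Conditions: NBS, MeCN, 0 to 25 °C, dark
Reagents that add atoms: N-bromosuccinimide, O=C1CCC(=O)N1Br
Why: Electrophilic aromatic bromination; the benzyloxy group is the dominant director and NBS in acetonitrile should brominate para to it, which is the position ortho to the side chain, in preference to the ortho sites. Ionic conditions in the dark avoid benzylic bromination.

Step 3
Reactants: 3 methyl 3-(5-benzyloxy-2-bromophenyl)propanoate; 4 4-benzyloxybenzyl chloride
Product: 6 methyl 3-[5-benzyloxy-2-(4-benzyloxybenzyl)phenyl]propanoate, via benzylzinc chloride 5 (not isolated)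
Conditions: 4, Zn dust, LiCl, THF, 25 °C; then 3, Pd(OAc)2 (2 mol %), SPhos (4 mol %), THF, 25 to 50 °C
Reagents that add atoms: none
Why: Negishi cross-coupling; zinc insertion into the benzylic chloride in the presence of LiCl gives 5, which tolerates the ester, and zerovalent palladium formed in situ couples it with the mono-ortho-substituted aryl bromide. A benzyl group has no β-hydrogen to eliminate.

Step 4
Reactants: 6 methyl 3-[5-benzyloxy-2-(4-benzyloxybenzyl)phenyl]propanoate
Product: 7 N-methoxy-N-methyl-3-[5-benzyloxy-2-(4-benzyloxybenzyl)phenyl]propanamide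
Conditions: MeNH(OMe)·HCl, i-PrMgCl, THF, −20 to 0 °C
Reagents that add atoms: N,O-dimethylhydroxylamine hydrochloride, CNOC.Cl
Why: Direct aminolysis of the ester by the chloromagnesium amide of N,O-dimethylhydroxylamine, the standard one-step Weinreb amide synthesis from esters. At low temperature the Grignard reagent acts only as a base.

Step 5
Reactants: 8 methyl 3-(4-hydroxyphenyl)propanoate
Product: 9 methyl 3-(4-benzyloxyphenyl)propanoate
Conditions: BnBr, K2CO3, acetone, reflux
Reagents that add atoms: benzyl bromide, BrCc1ccccc1
Why: Williamson ether synthesis, as in step 1.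

Step 6
Reactants: 9 methyl 3-(4-benzyloxyphenyl)propanoate (two molecules)
Product: 10 methyl 2-(4-benzyloxybenzyl)-5-(4-benzyloxyphenyl)-3-oxopentanoate (racemic)
Conditions: NaH, MeOH (cat.), THF, reflux; then 1 M HCl
Reagents that add atoms: none
Why: Claisen self-condensation of a simple ester; the equilibrium is pulled forward by deprotonation of the β-keto ester, which keeps one acidic α-hydrogen. The new stereocentre is racemic and is lost two steps later.

Step 7
Reactants: 10 methyl 2-(4-benzyloxybenzyl)-5-(4-benzyloxyphenyl)-3-oxopentanoate; 7 N-methoxy-N-methyl-3-[5-benzyloxy-2-(4-benzyloxybenzyl)phenyl]propanamide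
Product: 11 methyl 2,4-bis(4-benzyloxybenzyl)-7-[5-benzyloxy-2-(4-benzyloxybenzyl)phenyl]-3,5-dioxoheptanoate (mixture of diastereomers and enol forms)
Conditions: 10 (1.5 equiv), NaH, THF, 0 °C; n-BuLi, 0 °C; then 7, −78 to 0 °C; aq NH4Cl
Reagents that add atoms: none
Why: γ-Acylation of a β-keto ester dianion; the second, more basic carbanion at C4 is the reactive site, and the chelated tetrahedral adduct of the Weinreb amide persists until work-up, so the acidic tricarbonyl product cannot quench unreacted dianion. Both stereocentres are epimerisable and become sp2 in step 8, so no control is needed.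

Step 8
Reactants: 11 methyl 2,4-bis(4-benzyloxybenzyl)-7-[5-benzyloxy-2-(4-benzyloxybenzyl)phenyl]-3,5-dioxoheptanoate
Product: 12 3,5-bis(4-benzyloxybenzyl)-6-{2-[5-benzyloxy-2-(4-benzyloxybenzyl)phenyl]ethyl}-4-hydroxy-2H-pyran-2-one
Conditions: DBU, PhMe, 80 °C; then 1 M HCl
Reagents that add atoms: none
Why: Enol-lactonisation of a 3,5-dioxo ester (6-exo-trig attack of the C5 enolate oxygen on the ester carbonyl, loss of methanol), the standard closure to 3,5-disubstituted 4-hydroxy-2-pyrones. It is driven by formation of the conjugated, acidic pyrone.

Step 9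
Reactants: 12 3,5-bis(4-benzyloxybenzyl)-6-{2-[5-benzyloxy-2-(4-benzyloxybenzyl)phenyl]ethyl}-4-hydroxy-2H-pyran-2-one
Product: 13 3,5-bis(4-benzyloxybenzyl)-6-{2-[5-benzyloxy-2-(4-benzyloxybenzyl)phenyl]ethyl}-2-oxo-2H-pyran-4-yl 4-methylbenzenesulfonate
Conditions: TsCl, Et3N, DMAP (cat.), CH2Cl2, 0 to 25 °C
Reagents that add atoms: p-toluenesulfonyl chloride, Cc1ccc(cc1)S(Cl)(=O)=O
Why: O-Sulfonylation of the vinylogous acid; 4-hydroxy-2-pyrones normally react with sulfonyl chlorides at the C4 oxygen to give 4-sulfonyloxy-2-pyrones, which are stable and electron-poor.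

Step 10
Reactants: 14 chloroacetaldehyde dimethyl acetal; 4 4-benzyloxybenzyl chloride
Product: 16 1-methoxy-3-(4-benzyloxyphenyl)prop-1-yne, via lithium methoxyacetylide 15 (not isolated)
Conditions: Et2NH, n-BuLi (3.0 equiv each), THF, 0 °C; 14; then 4, NaI (cat.), DMPU, −78 to 25 °C; water quench, Et3N-deactivated silica
Reagents that add atoms: none
Why: Three equivalents of lithium diethylamide convert the chloroacetal into the lithium alkoxyacetylide by two eliminations and a deprotonation, and SN2 alkylation of such acetylides with reactive halides in a dipolar cosolvent is a known route to 1-alkoxyalkynes. Exactly three equivalents of base leave no amide to deprotonate the product.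

Step 11
Reactants: 13 3,5-bis(4-benzyloxybenzyl)-6-{2-[5-benzyloxy-2-(4-benzyloxybenzyl)phenyl]ethyl}-2-oxo-2H-pyran-4-yl 4-methylbenzenesulfonate; 16 1-methoxy-3-(4-benzyloxyphenyl)prop-1-yne
Product: 18 penta-O-benzyl bleochrin B C3 tosylate, via bridged lactone 17 (not isolated)
Conditions: 16 (3 equiv), BHT (cat.), PhMe (1 M), 160 °C, sealed base-washed tube
Reagents that add atoms: none
Why: Proposed new method: the tosyloxy-2-pyrone 13 is the electron-poor 4π partner and the ynol ether 16 the electron-rich 2π partner of an inverse-demand Diels–Alder reaction, in which the bond from the nucleophilic, benzyl-bearing alkyne carbon to pyrone C6 (the terminus conjugated to the lactone carbonyl) should run ahead of the bond from the methoxy-bearing carbon to pyrone C3. The closest known reaction type is the cycloaddition of 2-pyrones with ynamines, alkoxyalkynes and ketene acetals followed by loss of carbon dioxide, which has not been shown for a fully substituted 4-sulfonyloxy-2-pyrone with an internal alkoxyalkyne. Ring A closes by intermolecular [4+2] cycloaddition, both new bonds (C1–C2 and C5–C6 of ring A) joining the two components, through the 2-oxabicyclo[2.2.2]octa-5,7-dien-3-one 17. The two bridgehead stereocentres of 17 are fixed relative to each other by the bicycle and vanish when the lactone bridge leaves as CO2 in an irreversible retro-[4+2] step that gives the arene directly, so no stereocentre has to be controlled. The step needs one orientation, secured by matching the electrophilic pyrone C6 with the alkyne carbon remote from oxygen, where the ynol ether is most nucleophilic. It also needs the cycloaddition to outrun decay of the ynol ether, which is helped by the methyl ether having no β-hydrogen, so the retro-ene fragmentation to a ketene open to higher alkoxyalkynes is excluded. The sulfonate makes the diene more electron-poor than a 4-alkoxy or 4-hydroxy group would and keeps the C3 oxygen distinct from the C1 methoxy group delivered by the alkyne. Excess alkyne, high concentration and a sealed vessel are meant to compensate for the tetrasubstituted diene.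

Step 12
Reactants: 18 penta-O-benzyl bleochrin B C3 tosylate
Product: 19 penta-O-benzyl bleochrin B (free C3 hydroxyl)
Conditions: KOH, 1,4-dioxane/H2O (4:1), 100 °C; then 1 M HCl
Reagents that add atoms: none
Why: Alkaline hydrolysis of an aryl sulfonate by hydroxide attack at sulfur; benzyl ethers, the methyl ether and the diarylmethane units are stable to hot alkali. The aqueous medium avoids forming an alkyl tosylate that could O-alkylate the liberated phenoxide.

Step 13
Reactants: 19 penta-O-benzyl bleochrin B (free C3 hydroxyl)
Product: 20 bleochrin B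
Conditions: H2 (1 atm), 10% Pd/C, EtOAc/MeOH (1:1), 25 °C
Reagents that add atoms: none
Why: Hydrogenolysis of five aryl benzyl ethers under neutral conditions; the methyl ether and the diarylmethane C–C bonds are not cleaved, and no acid or base is present to trigger quinone methide chemistry of the free 4-hydroxybenzyl groups.

## Compound list

1 | methyl 3-(3-hydroxyphenyl)propanoate | COC(=O)CCc1cccc(O)c1 | starting material
2 | methyl 3-(3-benzyloxyphenyl)propanoate | COC(=O)CCc1cccc(OCc2ccccc2)c1 | intermediate
3 | methyl 3-(5-benzyloxy-2-bromophenyl)propanoate | COC(=O)CCc1cc(OCc2ccccc2)ccc1Br | intermediate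
4 | 4-benzyloxybenzyl chloride | ClCc1ccc(OCc2ccccc2)cc1 | starting material
5 | (4-benzyloxybenzyl)zinc chloride, not isolated | Cl[Zn]Cc1ccc(OCc2ccccc2)cc1 | intermediate
6 | methyl 3-[5-benzyloxy-2-(4-benzyloxybenzyl)phenyl]propanoate | COC(=O)CCc1cc(OCc2ccccc2)ccc1Cc1ccc(OCc2ccccc2)cc1 | intermediate
7 | N-methoxy-N-methyl-3-[5-benzyloxy-2-(4-benzyloxybenzyl)phenyl]propanamide | CON(C)C(=O)CCc1cc(OCc2ccccc2)ccc1Cc1ccc(OCc2ccccc2)cc1 | intermediate
8 | methyl 3-(4-hydroxyphenyl)propanoate | COC(=O)CCc1ccc(O)cc1 | starting material
9 | methyl 3-(4-benzyloxyphenyl)propanoate | COC(=O)CCc1ccc(OCc2ccccc2)cc1 | intermediate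
10 | methyl 2-(4-benzyloxybenzyl)-5-(4-benzyloxyphenyl)-3-oxopentanoate, racemic | COC(=O)C(Cc1ccc(OCc2ccccc2)cc1)C(=O)CCc1ccc(OCc2ccccc2)cc1 | intermediate
11 | methyl 2,4-bis(4-benzyloxybenzyl)-7-[5-benzyloxy-2-(4-benzyloxybenzyl)phenyl]-3,5-dioxoheptanoate, mixture of diastereomers, drawn as the triketo form | COC(=O)C(Cc1ccc(OCc2ccccc2)cc1)C(=O)C(Cc1ccc(OCc2ccccc2)cc1)C(=O)CCc1cc(OCc2ccccc2)ccc1Cc1ccc(OCc2ccccc2)cc1 | intermediate
12 | 3,5-bis(4-benzyloxybenzyl)-6-{2-[5-benzyloxy-2-(4-benzyloxybenzyl)phenyl]ethyl}-4-hydroxy-2H-pyran-2-one | O=C1OC(CCc2cc(OCc3ccccc3)ccc2Cc2ccc(OCc3ccccc3)cc2)=C(Cc2ccc(OCc3ccccc3)cc2)C(O)=C1Cc1ccc(OCc2ccccc2)cc1 | intermediate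
13 | 3,5-bis(4-benzyloxybenzyl)-6-{2-[5-benzyloxy-2-(4-benzyloxybenzyl)phenyl]ethyl}-2-oxo-2H-pyran-4-yl 4-methylbenzenesulfonate | O=C1OC(CCc2cc(OCc3ccccc3)ccc2Cc2ccc(OCc3ccccc3)cc2)=C(Cc2ccc(OCc3ccccc3)cc2)C(OS(=O)(=O)c2ccc(C)cc2)=C1Cc1ccc(OCc2ccccc2)cc1 | intermediate
14 | chloroacetaldehyde dimethyl acetal | COC(CCl)OC | starting material
15 | lithium methoxyacetylide, not isolated | COC#C[Li] | intermediate
16 | 1-methoxy-3-(4-benzyloxyphenyl)prop-1-yne | COC#CCc1ccc(OCc2ccccc2)cc1 | intermediate
17 | 4,6,7-tris(4-benzyloxybenzyl)-1-{2-[5-benzyloxy-2-(4-benzyloxybenzyl)phenyl]ethyl}-8-methoxy-3-oxo-2-oxabicyclo[2.2.2]octa-5,7-dien-5-yl 4-methylbenzenesulfonate, racemic, bridgeheads fixed relative to each other by the bicycle, not isolated | O=C1OC2(CCc3cc(OCc4ccccc4)ccc3Cc3ccc(OCc4ccccc4)cc3)C(Cc3ccc(OCc4ccccc4)cc3)=C(OS(=O)(=O)c3ccc(C)cc3)C1(Cc1ccc(OCc3ccccc3)cc1)C(OC)=C2Cc1ccc(OCc2ccccc2)cc1 | intermediate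
18 | penta-O-benzyl bleochrin B C3 tosylate | COc1c(Cc2ccc(OCc3ccccc3)cc2)c(OS(=O)(=O)c2ccc(C)cc2)c(Cc2ccc(OCc3ccccc3)cc2)c(CCc2cc(OCc3ccccc3)ccc2Cc2ccc(OCc3ccccc3)cc2)c1Cc1ccc(OCc2ccccc2)cc1 | intermediate
19 | penta-O-benzyl bleochrin B, C3 hydroxyl free | COc1c(Cc2ccc(OCc3ccccc3)cc2)c(O)c(Cc2ccc(OCc3ccccc3)cc2)c(CCc2cc(OCc3ccccc3)ccc2Cc2ccc(OCc3ccccc3)cc2)c1Cc1ccc(OCc2ccccc2)cc1 | intermediate
20 | bleochrin B | COc1c(Cc2ccc(O)cc2)c(O)c(Cc2ccc(O)cc2)c(CCc2cc(O)ccc2Cc2ccc(O)cc2)c1Cc1ccc(O)cc1 | target

## Step count and least certain steps

Total: 13 steps. Longest linear sequence: 10 steps (steps 1, 2, 3, 4, 7, 8, 9, 11, 12, 13).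

**Step 11 (key step, proposed new method).** The most likely failure is that the tetrasubstituted diene reacts too slowly, so the ynol ether is consumed first by propargyl–allenyl isomerisation, oligomerisation or [2+2] addition to the lactone carbonyl. A second risk is partial reversal of orientation at the hindered C6 terminus. The fallback sets out from 16 and 13 and returns at 18, replacing the alkyne by a ketene acetal in the established pyrone–ketene acetal arene synthesis. Base-catalysed addition of methanol to 16 (NaOMe cat., MeOH), a known reaction of 1-alkoxyalkynes, should give 1-benzyloxy-4-(3,3-dimethoxyprop-2-enyl)benzene F1, a stronger and thermally more robust nucleophile. Heating F1 with 13 should give the bridged lactone acetal F2, which loses CO2 to the 5,5-dimethoxycyclohexa-1,3-diene F3. Elimination of methanol across C1–C6 of F3 then gives 18 with the same orientation.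

**Step 7.** The hindered γ-carbanion may deprotonate the enolisable amide instead of adding to it, leading to low conversion and recovered 10. The fallback sets out from 7 and 10 and returns at 11, moving the coupling to the aldehyde oxidation level. DIBAL-H reduction of 7 should give 3-[5-benzyloxy-2-(4-benzyloxybenzyl)phenyl]propanal F4. Aldol addition of the dianion of 10 to F4 gives the 5-hydroxy-3-oxo ester F5 as a diastereomer mixture, and Dess–Martin oxidation of F5 gives 11.

**Step 10.** Proton transfer from the doubly activated CH2 of the product to unreacted acetylide may cause isomerisation to the allenyl ether or a second alkylation, and the ynol ether may hydrate on acidic silica. The fallback sets out from 15 (made from 14) and 4 and returns at 16, forming the same bond under neutral conditions. Quenching 15 with Bu3SnCl should give tributyl(methoxyethynyl)stannane F6, and Stille coupling of F6 with 4 under Pd(PPh3)4 catalysis (zerovalent palladium, THF, 60 °C) gives 16 without any carbanion present.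

**Step 12.** Hydroxide attack at sulfur may be slow because the sulfonate is flanked by two benzyl groups, leading to incomplete cleavage on prolonged heating. The fallback sets out from 18 and returns at 19, replacing nucleophilic attack by electron transfer. Mg turnings in MeOH/THF should cleave the S–O bond reductively to the phenoxide and a sulfinate, a process that does not depend on access to sulfur and leaves benzyl ethers intact; it passes through no new compound F0.

## Further compounds

F1 | step 11 | 1-benzyloxy-4-(3,3-dimethoxyprop-2-enyl)benzene | COC(OC)=CCc1ccc(OCc2ccccc2)cc1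
F2 | step 11 | 4,6,7-tris(4-benzyloxybenzyl)-1-{2-[5-benzyloxy-2-(4-benzyloxybenzyl)phenyl]ethyl}-8,8-dimethoxy-3-oxo-2-oxabicyclo[2.2.2]oct-5-en-5-yl 4-methylbenzenesulfonate, mixture of diastereomers | O=C1OC2(CCc3cc(OCc4ccccc4)ccc3Cc3ccc(OCc4ccccc4)cc3)C(Cc3ccc(OCc4ccccc4)cc3)=C(OS(=O)(=O)c3ccc(C)cc3)C1(Cc1ccc(OCc3ccccc3)cc1)C(OC)(OC)C2Cc1ccc(OCc2ccccc2)cc1
F3 | step 11 | 2,4,6-tris(4-benzyloxybenzyl)-5-{2-[5-benzyloxy-2-(4-benzyloxybenzyl)phenyl]ethyl}-1,1-dimethoxycyclohexa-2,4-dien-3-yl 4-methylbenzenesulfonate, racemic | COC1(OC)C(Cc2ccc(OCc3ccccc3)cc2)C(CCc2cc(OCc3ccccc3)ccc2Cc2ccc(OCc3ccccc3)cc2)=C(Cc2ccc(OCc3ccccc3)cc2)C(OS(=O)(=O)c2ccc(C)cc2)=C1Cc1ccc(OCc2ccccc2)cc1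
F4 | step 7 | 3-[5-benzyloxy-2-(4-benzyloxybenzyl)phenyl]propanal | O=CCCc1cc(OCc2ccccc2)ccc1Cc1ccc(OCc2ccccc2)cc1
F5 | step 7 | methyl 2,4-bis(4-benzyloxybenzyl)-7-[5-benzyloxy-2-(4-benzyloxybenzyl)phenyl]-5-hydroxy-3-oxoheptanoate, mixture of diastereomers | COC(=O)C(Cc1ccc(OCc2ccccc2)cc1)C(=O)C(Cc1ccc(OCc2ccccc2)cc1)C(O)CCc1cc(OCc2ccccc2)ccc1Cc1ccc(OCc2ccccc2)cc1
F6 | step 10 | tributyl(methoxyethynyl)stannane | COC#C[Sn](CCCC)(CCCC)CCCC
F0 | step 12 | none | none
A1 | alternative 1 | tetra-aldehyde with 3-oxopropyl arms at C2, C4 and C6 of ring A and at B2 of ring B, C3 and B5 oxygens benzylated | COc1c(CCC=O)c(OCc2ccccc2)c(CCC=O)c(CCc2cc(OCc3ccccc3)ccc2CCC=O)c1CCC=O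
A2 | alternative 1 | but-3-en-2-one | CC(=O)C=C
A3 | alternative 1 | tetrakis(4-oxocyclohex-2-enylmethyl) core, mixture of diastereomers | COc1c(CC2C=CC(=O)CC2)c(OCc2ccccc2)c(CC2C=CC(=O)CC2)c(CCc2cc(OCc3ccccc3)ccc2CC2C=CC(=O)CC2)c1CC1C=CC(=O)CC1
A4 | alternative 2 | alkynone joining the but-3-ynyl chain on C5 of ring A to a 4-benzyloxybenzoyl group | COc1c(Cc2ccc(OCc3ccccc3)cc2)c(OCc2ccccc2)c(Cc2ccc(OCc3ccccc3)cc2)c(CCC#CC(=O)c2ccc(OCc3ccccc3)cc2)c1Cc1ccc(OCc2ccccc2)cc1
A5 | alternative 2 | (E)-1-methoxy-3-trimethylsilyloxybuta-1,3-diene | CO/C=C/C(=C)O[Si](C)(C)C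
A6 | alternative 2 | ring B phenol with a 4-benzyloxybenzoyl group on B6 | COc1c(Cc2ccc(OCc3ccccc3)cc2)c(OCc2ccccc2)c(Cc2ccc(OCc3ccccc3)cc2)c(CCc2cc(O)ccc2C(=O)c2ccc(OCc3ccccc3)cc2)c1Cc1ccc(OCc2ccccc2)cc1
A7 | alternative 3 | 2,4-bis(4-benzyloxybenzyl)-3-{2-[5-benzyloxy-2-(4-benzyloxybenzyl)phenyl]ethyl}cyclobut-2-en-1-one, racemic | O=C1C(Cc2ccc(OCc3ccccc3)cc2)C(CCc2cc(OCc3ccccc3)ccc2Cc2ccc(OCc3ccccc3)cc2)=C1Cc1ccc(OCc2ccccc2)cc1
A8 | alternative 3 | penta-O-benzyl bleochrin B with the C3 hydroxyl free, identical with 19 | COc1c(Cc2ccc(OCc3ccccc3)cc2)c(O)c(Cc2ccc(OCc3ccccc3)cc2)c(CCc2cc(OCc3ccccc3)ccc2Cc2ccc(OCc3ccccc3)cc2)c1Cc1ccc(OCc2ccccc2)cc1
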